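The earlier runs and the new flask were computed from invented constants.

Follow the reagent.

| setting | summer | noon | flask |
|---|---|---|---|
| substrate | 1 mM | 1 mM | 1.0 mM |
| partner | 2 mM | 4 mM | 2.00 mM |
| reagent | 1.5 mM | 1.5 mM | 1.50 mM |
| protic impurity | 0.30 mM | 0.30 mM | 0.300 mM |
| remark | the very flask that is asked about, followed so far | run made earlier |  |
| time |  |  | 4.0 min |

| summer: time / min | summer: product / % | noon: time / s | noon: product / % |
|---|---|---|---|
| 0.833 | 57 | 10.0 | 33 |
| 1.50 | 55 | 30.0 | 36 |
| 2.50 | 55 | 50.0 | 38 |
| 3.00 | 56 | 80.0 | 37 |

(readings scatter by 2 percentage points)

- additions leave the volume as it is
- the earlier runs were read with a standard deviation of 2 percentage points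
- a reading or a percentage of product counts all its forms, free or not

- elm: change nothing and wait 2.0 min more
- ash: at 4.0 min add substrate, 50.0% of the amount charged, then wait 2.0 min
- maple: at 4.0 min add reagent, 50.0% of the amount charged, then wait 2.0 min

- product, in percent of the substrate first charged, at 4.0 min
- the remedy with the largest gain of product, or "none" below 2 percentage points (elm / ash / maple / none)
- product present, in percent of the substrate first charged, after ash
- product present, in percent of the substrate first charged, after maple

The summer readings stand flat at a mean of 55.8%, and the noon readings at 36.0%. So the summer flask should read about that first mean at 4.0 min, and elm should gain nothing. Ash should gain nothing either if the reagent has stopped the run. The noon run, with 4 mM of partner against 2 mM, has the lower plateau, so partner seems to compete for reagent.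

A first hand estimate lets the impurity take its whole charge, which leaves 1.20 mM of reagent. On that footing the summer readings put substrate at 0.442 mM and partner at 1.36 mM in this flask. The selectivity factor is the logarithm of substrate charged over left, divided by the same logarithm for partner. It stays constant through a run if both take reagent first-order. It reads 2.10 in summer and 1.89 at noon.

Taking it as 2, maple's 0.750 mM of reagent leaves product at 81.9%.

The weak link is the impurity's share. If it takes nothing, the reckoned partner is 1.06 mM and the factor reads 1.28 in summer and 1.33 at noon, so the two runs lie close together on either footing. A round factor of 1 on that footing gives 77.9% after maple. This reckoning therefore commits to maple, with product between these two values.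

The forecast gives 56% (54% to 58%), 56% after ash (53.5% to 59%), 82% after maple (76% to 87%), and maple as best: “More partner lowers the yield, so partner must compete with substrate for the reagent.”

The flask gives 56.0%, 56.0% after ash, 79.4% after maple, and maple as best, with a gain of 23 percentage points.

    substrate + reagent → open intermediate (k = 61.1 M⁻¹ s⁻¹)
    reagent + protic impurity → quenched reagent (k = 11.4 M⁻¹ s⁻¹)
    reagent + partner → second intermediate (k = 44.3 M⁻¹ s⁻¹)
    reagent + product ⇌ idle adduct, settled at all times (K = 830 M⁻¹)
    open intermediate + second intermediate → product (k = 790 M⁻¹ s⁻¹)

The flask has come to rest. After ten times the asked time, at 40.0 min, product is 56.0%, substrate 44.0%, partner 55.1% of its own charge and reagent, the limiting reagent, 0%. The flask's remainders of substrate and partner put the factor at 1.38, against the 2 taken above. The answer to "now" would lie outside the forecast's range in a run charged with 1.35 mM or 1.65 mM of reagent, or with 1.70 mM or 2.36 mM of partner, the rest held, since each moves it by 5 points.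

For the neighbour with 5.0 mM of partner, a factor of 2 and 1.20 mM of reagent give 32.1% of product. That neighbour gives 30.8%, with 69.2% of its substrate left and a factor of 1.38 on its remainders.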